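**Retrosynthetic overview**

- The strategy rests on the tetrahydrofuran ring of the 2,7-dioxabicyclo[3.2.1]octan-3-one, O-7–C-1 (acetal carbon)–C-8 (bridge CH carrying the hydroazulene)–C-5 (branch CH)–C-6 (CH–CO2Me): this row of four carbons is what a 2-bromoacetal radical builds when it closes onto an allylic alcohol.
- Acetate ⇒ lactone enolate hydroxylation; δ-lactone ⇒ tert-butyl acetate arm closing on the acetal carbon; C-8–C-5 bond and tetrahydrofuran ⇒ cathodic 5-exo cyclisation of a bromoacetal assembled from a hydroazulenyl enol ether, NBS and an (R)-hydroxy diester (cross-metathesis product).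
- Hydroazulene: enol ether ⇐ allyl ketone ⇐ Sakurai allylation of a bicyclic enone ⇐ copper hydride reductive aldol of an enone ketone ⇐ Stork–Danheiser transposition on cycloheptane-1,3-dione.
- Ring order: seven-membered carbocycle (bought), cyclopentane (step 4), tetrahydrofuran (step 12), δ-lactone (step 13).

Key step: step 12

Locants: bicyclic carbocycles carry the azulene numbering of the target (C-1 quaternary carbon, C-3a and C-8a ring fusion, C-4 geminal dimethyl carbon, C-8 carbonyl or methylidene carbon); the dioxabicyclooctanone is numbered C-1 (acetal), O-2, C-3 (C=O), C-4, C-5, C-6, O-7, C-8.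
Assumption: methyl (R)-2-hydroxybut-3-enoate is bought as the single enantiomer.
Assumption: the antipode of DTBM-SEGPHOS quoted in step 4 follows the facial sense usual for 3-alkylcycloalkenones; should hydride arrive on the other face, the other antipode is used and nothing else changes.

**Route**

Step 1
Reactants: 1 cycloheptane-1,3-dione
Product: 2 3-(2-methylpropoxy)cyclohept-2-en-1-one
Conditions: 2-methylpropan-1-ol, p-TsOH·H2O (cat.), toluene, reflux, Dean–Stark
Reagents that add atoms: 2-methylpropan-1-ol, CC(C)CO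
Why: Acid-catalysed condensation of the cyclic 1,3-dione with the alcohol under azeotropic removal of water gives the vinylogous ester (enol etherification), which tells the two carbonyl groups apart without forming a stereocentre.

Step 2
Reactants: 2 3-(2-methylpropoxy)cyclohept-2-en-1-one
Product: 6 7,7-dimethyl-3-(2-methylpropoxy)cyclohept-2-en-1-one, via lithium enolate 3 (not isolated), via 7-methyl vinylogous ester 4 (not isolated), via methylated lithium enolate 5 (not isolated)
Conditions: LiN(iPr)2 (1.1 equiv), THF, −78 °C; MeI, −78 → 0 °C; then LiN(iPr)2 (1.2 equiv), −78 °C; MeI, → rt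
Reagents that add atoms: iodomethane, CI
Why: Kinetic deprotonation of the vinylogous ester takes place at the α′ carbon and each cross-conjugated enolate is methylated there (enolate alkylation), so that this carbon becomes the geminal dimethyl carbon and keeps no stereocentre.

Step 3
Reactants: 6 7,7-dimethyl-3-(2-methylpropoxy)cyclohept-2-en-1-one; 7 2-(2-bromoethyl)-2-methyl-1,3-dioxolane
Product: 10 4,4-dimethyl-3-(3-oxobutyl)cyclohept-2-en-1-one, via Grignard reagent 8 (not isolated), via tertiary allylic carbinol 9 (not isolated)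
Conditions: 7, Mg, THF, rt; then CeCl3, 6, THF, −78 → 0 °C; then 2 M HCl, THF, rt
Reagents that add atoms: water, O
Why: Stork–Danheiser transposition, in which the cerium-modified Grignard reagent adds 1,2 to the hindered carbonyl and aqueous acid then ionises the tertiary allylic carbinol, hydrolyses the enol ether to the transposed enone and unmasks the methyl ketone, so that the side chain sits on the carbon next to the geminal dimethyl group and no stereocentre is formed.

Step 4
Reactants: 10 4,4-dimethyl-3-(3-oxobutyl)cyclohept-2-en-1-one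
Product: 12 (1S,3aR,8aR)-1-hydroxy-1,4,4-trimethylperhydroazulen-8-one, via dimethylphenylsilyl ether 11 (not isolated)
Conditions: Cu(OAc)2·H2O (5 mol %), (S)-DTBM-SEGPHOS (5.5 mol %), PhMe2SiH (1.5 equiv), toluene, −10 °C; then 1 M HCl, THF, 0 °C
Reagents that add atoms: none
Why: Copper hydride reductive aldol cyclisation, in which the ligand-bound copper hydride delivers hydride to one face of the β-carbon and so sets C-3a, the copper enolate adds 5-exo to the methyl ketone from the face that carries its tether and so makes the ring fusion cis, and the carbinol centre, expected with hydroxyl cis to C-8 from a chelated chair, is of no consequence because the next step removes it.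

Step 5
Reactants: 12 (1S,3aR,8aR)-1-hydroxy-1,4,4-trimethylperhydroazulen-8-one
Product: 13 (3aS)-1,4,4-trimethyl-3,3a,4,5,6,7-hexahydroazulen-8(2H)-one
Conditions: p-TsOH·H2O (10 mol %), toluene, 80 °C, 4 Å molecular sieves
Reagents that add atoms: none
Why: Acid-catalysed dehydration of the tertiary aldol (E1) should give the conjugated tetrasubstituted enone as the thermodynamic sink, and C-3a is kept because it is not a γ-position of the enone and cannot enolise through it.

Step 6
Reactants: 13 (3aS)-1,4,4-trimethyl-3,3a,4,5,6,7-hexahydroazulen-8(2H)-one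
Product: 15 (1S,3aR,8aR)-1,4,4-trimethyl-1-(prop-2-en-1-yl)perhydroazulen-8-one, via trichlorotitanium enolate 14 (not isolated)
Conditions: TiCl4 (1.2 equiv), CH2Cl2, −78 °C; allyltrimethylsilane (1.5 equiv), −78 → −40 °C; then saturated aqueous NH4Cl at −78 °C
Reagents that add atoms: allyltrimethylsilane, C=CC[Si](C)(C)C
Why: Hosomi–Sakurai conjugate allylation of an s-cis enone of the pulegone kind, in which the allylsilane adds to C-1 on the face of H-3a, away from C-4 and its geminal methyl groups, so that the quaternary centre carries the allyl group on the convex face, and the titanium enolate is protonated at C-8a in the cold from the same open face, which should give the cis ring fusion.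

Step 7
Reactants: 15 (1S,3aR,8aR)-1,4,4-trimethyl-1-(prop-2-en-1-yl)perhydroazulen-8-one
Product: 18 (1S,3aR,8aR)-1-(2,2-dimethoxyethyl)-1,4,4-trimethylperhydroazulen-8-one, via ozonide 16 (not isolated), via keto aldehyde 17 (not isolated)
Conditions: O3, CH2Cl2, −78 °C; PPh3, → rt; then CH(OMe)3, PPTS (cat.), MeOH, rt
Reagents that add atoms: trimethyl orthoformate, COC(OC)OC; methanol, CO
Why: Ozonolysis of the monosubstituted alkene with reductive work-up followed by acid-catalysed acetalisation, in which the unhindered aldehyde forms its dimethyl acetal while the hindered ketone beside the ring fusion does not, and the weak pyridinium acid should leave C-8a alone.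

Step 8
Reactants: 18 (1S,3aR,8aR)-1-(2,2-dimethoxyethyl)-1,4,4-trimethylperhydroazulen-8-one
Product: 19 (1S,3aR,8aS)-1-(2,2-dimethoxyethyl)-1,4,4-trimethyl-8-methylideneperhydroazulene
Conditions: Cp2TiMe2 (2.5 equiv), toluene, 70 °C, dark
Reagents that add atoms: dimethyltitanocene, C[Ti](C)(C1C=CC=C1)C1C=CC=C1
Why: Petasis methylenation, in which the titanocene methylidene formed on heating converts the hindered ketone into the methylidene group by [2+2] addition and cycloreversion in a non-basic medium, so that C-8a is not epimerised and the acetal is untouched.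

Step 9
Reactants: 19 (1S,3aR,8aS)-1-(2,2-dimethoxyethyl)-1,4,4-trimethyl-8-methylideneperhydroazulene
Product: 20 (1R,3aR,8aS)-1-[(E)-2-methoxyethenyl]-1,4,4-trimethyl-8-methylideneperhydroazulene
Conditions: TMSOTf (1.3 equiv), iPr2NEt (1.6 equiv), CH2Cl2, −20 °C → rt
Reagents that add atoms: none
Why: Silyl triflate and amine eliminate methanol from the dimethyl acetal by way of the oxocarbenium ion (acetal-to-enol-ether elimination), the (E)-isomer being favoured because the quaternary substituent avoids the methoxy group, and the buffered medium spares the methylidene group.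

Step 10
Reactants: 21 methyl (R)-2-hydroxybut-3-enoate; 22 tert-butyl acrylate
Product: 23 5-tert-butyl 1-methyl (2R,3E)-2-hydroxypent-3-enedioate
Conditions: second-generation Hoveyda–Grubbs catalyst RuCl2(H2IMes)(=CH–C6H4-2-OiPr) (3 mol %), 22 (3 equiv), CH2Cl2, 40 °C
Reagents that add atoms: none
Why: Olefin cross-metathesis of the allylic alcohol with an excess of the slowly homodimerising acrylate should give the (E)-enoate, and the neutral medium leaves the base-sensitive carbinol stereocentre untouched.

Step 11
Reactants: 20 (1R,3aR,8aS)-1-[(E)-2-methoxyethenyl]-1,4,4-trimethyl-8-methylideneperhydroazulene; 23 5-tert-butyl 1-methyl (2R,3E)-2-hydroxypent-3-enedioate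
Product: 24 5-tert-butyl 1-methyl (2R,3E)-2-{(1S,2S)-2-bromo-1-methoxy-2-[(1R,3aR,8aS)-1,4,4-trimethyl-8-methylidenedecahydroazulen-1-yl]ethoxy}pent-3-enedioate
Conditions: 23 (2 equiv), NBS (1.05 equiv), CH2Cl2, −78 → −30 °C, dark; chromatography to take the (S)-acetal epimer
Reagents that add atoms: N-bromosuccinimide, O=C1CCC(=O)N1Br
Why: Bromoalkoxylation of the enol ether (haloetherification), in which NBS brominates the electron-rich β-carbon far faster than the methylidene group and the alcohol captures the α-bromo oxocarbenium ion anti to bromine, which should give two anti adducts that differ at both new carbons; the one with the (S)-acetal carbon is taken, and its bromide epimer serves equally because that carbon becomes a planar radical in the next step.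

Step 12
Reactants: 24 5-tert-butyl 1-methyl (2R,3E)-2-{(1S,2S)-2-bromo-1-methoxy-2-[(1R,3aR,8aS)-1,4,4-trimethyl-8-methylidenedecahydroazulen-1-yl]ethoxy}pent-3-enedioate
Product: 25 methyl (2R,3R,4R,5S)-3-(2-tert-butoxy-2-oxoethyl)-5-methoxy-4-[(1R,3aR,8aS)-1,4,4-trimethyl-8-methylidenedecahydroazulen-1-yl]oxolane-2-carboxylate
Conditions: [Ni(cyclam)](ClO4)2 (20 mol %), NH4ClO4 (3 equiv), Et4NClO4 (0.1 M), DMF, carbon-fibre cathode at −1.5 V vs SCE, divided cell, 20 °C
Reagents that add atoms: none
Why: The cathode reduces the divalent nickel complex to monovalent nickel, which transfers an electron to the C–Br bond and gives, from either bromide epimer, the same planar secondary radical beside the quaternary carbon; this nucleophilic radical adds to the β-carbon of the tert-butyl enoate, and the α-ester radical is reduced and protonated by NH4+, the closest known reaction type being the nickel-mediated electroreductive cyclisation of allylic 2-bromoacetals (the cathodic form of the Ueno–Stork reaction). The tetrahydrofuran closes in the 5-exo-trig mode through a chair-like transition state. The branch CH is set by the bought carbinol centre, whose methyl ester sits pseudo-equatorial so that the acetate arm ends trans to it. The bridge CH is set by the acetal carbon: in the (S)-acetal the methoxy group is pseudo-equatorial as well and the hydroazulenyl group takes the outside position on the radical carbon, where it eclipses only the acetal hydrogen, so that it ends trans to methoxy and cis to the acetate arm. The step needs ring closure to outrun reduction of the open radical, which the electron-poor enoate and the low standing concentration of the mediator secure, and it needs the all-equatorial chair, which is why only this acetal epimer is used; closure onto the ring methylidene group would be 4-exo or 5-endo and is not expected.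

Step 13
Reactants: 25 methyl (2R,3R,4R,5S)-3-(2-tert-butoxy-2-oxoethyl)-5-methoxy-4-[(1R,3aR,8aS)-1,4,4-trimethyl-8-methylidenedecahydroazulen-1-yl]oxolane-2-carboxylate
Product: 27 methyl (1S,5R,6R,8R)-3-oxo-8-[(1R,3aR,8aS)-1,4,4-trimethyl-8-methylidenedecahydroazulen-1-yl]-2,7-dioxabicyclo[3.2.1]octane-6-carboxylate, via trimethylsilyl ester 26 (not isolated)
Conditions: TMSOTf (2.2 equiv), 2,6-lutidine (3 equiv), CH2Cl2, −78 → 0 °C
Reagents that add atoms: none
Why: Silyl triflate converts the tert-butyl ester into the trimethylsilyl ester with loss of 2-methylpropene and ionises the methyl acetal to the oxocarbenium ion, which the silyl ester on the cis arm captures (lactonisation by acetal exchange) on the only face that arm can reach, while the lutidine buffer and the trans placement of the methylidene group across the cyclopentane should prevent alkene isomerisation and a Prins closure.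

Step 14
Reactants: 27 methyl (1S,5R,6R,8R)-3-oxo-8-[(1R,3aR,8aS)-1,4,4-trimethyl-8-methylidenedecahydroazulen-1-yl]-2,7-dioxabicyclo[3.2.1]octane-6-carboxylate
Product: 29 methyl (1S,4S,5S,6R,8R)-4-hydroxy-3-oxo-8-[(1R,3aR,8aS)-1,4,4-trimethyl-8-methylidenedecahydroazulen-1-yl]-2,7-dioxabicyclo[3.2.1]octane-6-carboxylate, via potassium enolate 28 (not isolated)
Conditions: KN(SiMe3)2 (1.1 equiv), THF, −78 °C; 2-(phenylsulfonyl)-3-phenyloxaziridine (1.5 equiv), −78 °C; AcOH quench at −78 °C
Reagents that add atoms: 2-(phenylsulfonyl)-3-phenyloxaziridine, O=S(=O)(c1ccccc1)N1OC1c1ccccc1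
Why: Lactone enolate hydroxylation with an N-sulfonyloxaziridine, in which the bulky amide base removes a lactone α-hydrogen, far more acidic than the tertiary α-alkoxy C–H of the methyl ester, and the oxidant attacks the enolate anti to the axial hydroazulenyl group on C-8, so that the new hydroxyl is equatorial and trans to that group.

Step 15
Reactants: 29 methyl (1S,4S,5S,6R,8R)-4-hydroxy-3-oxo-8-[(1R,3aR,8aS)-1,4,4-trimethyl-8-methylidenedecahydroazulen-1-yl]-2,7-dioxabicyclo[3.2.1]octane-6-carboxylate
Product: 30 methyl (1S,4S,5R,6R,8R)-4-acetoxy-3-oxo-8-[(1R,3aR,8aS)-1,4,4-trimethyl-8-methylidenedecahydroazulen-1-yl]-2,7-dioxabicyclo[3.2.1]octane-6-carboxylate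
Conditions: Ac2O, pyridine, DMAP (cat.), CH2Cl2, 0 °C → rt
Reagents that add atoms: acetic anhydride, CC(=O)OC(C)=O
Why: DMAP-catalysed acyl transfer to the secondary alcohol proceeds with retention at carbon and should give the target.

**Compound list**

1 | cycloheptane-1,3-dione | O=C1CCCCC(=O)C1 | starting material
2 | 3-(2-methylpropoxy)cyclohept-2-en-1-one | CC(C)COC1=CC(=O)CCCC1 | intermediate
3 | lithium 6-(2-methylpropoxy)cyclohepta-1,6-dien-1-olate | [Li+].CC(C)COC1=CC([O-])=CCCC1 | intermediate
4 | 7-methyl-3-(2-methylpropoxy)cyclohept-2-en-1-one (racemic) | CC(C)COC1=CC(=O)C(C)CCC1 | intermediate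
5 | lithium 2-methyl-6-(2-methylpropoxy)cyclohepta-1,6-dien-1-olate | [Li+].CC(C)COC1=CC([O-])=C(C)CCC1 | intermediate
6 | 7,7-dimethyl-3-(2-methylpropoxy)cyclohept-2-en-1-one | CC(C)COC1=CC(=O)C(C)(C)CCC1 | intermediate
7 | 2-(2-bromoethyl)-2-methyl-1,3-dioxolane | CC1(CCBr)OCCO1 | starting material
8 | bromo[2-(2-methyl-1,3-dioxolan-2-yl)ethyl]magnesium | CC1(CC[Mg]Br)OCCO1 | intermediate
9 | 7,7-dimethyl-1-[2-(2-methyl-1,3-dioxolan-2-yl)ethyl]-3-(2-methylpropoxy)cyclohept-2-en-1-ol (racemic; present as its alkoxide until the acid is added) | CC(C)COC1=CC(O)(CCC2(C)OCCO2)C(C)(C)CCC1 | intermediate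
10 | 4,4-dimethyl-3-(3-oxobutyl)cyclohept-2-en-1-one | CC(=O)CCC1=CC(=O)CCCC1(C)C | intermediate
11 | (1S,3aR,8aR)-1-[dimethyl(phenyl)silyloxy]-1,4,4-trimethylperhydroazulen-8-one (cis-fused) | O=C1CCCC(C)(C)[C@@H]2CC[C@@](O[Si](C)(C)c3ccccc3)(C)[C@H]12 | intermediate
12 | (1S,3aR,8aR)-1-hydroxy-1,4,4-trimethylperhydroazulen-8-one (cis-fused, hydroxyl cis to C-8) | O=C1CCCC(C)(C)[C@@H]2CC[C@@](O)(C)[C@H]12 | intermediate
13 | (3aS)-1,4,4-trimethyl-3,3a,4,5,6,7-hexahydroazulen-8(2H)-one | O=C1CCCC(C)(C)[C@@H]2CCC(C)=C12 | intermediate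
14 | trichlorotitanium enolate of 15 (C-8 oxygen on titanium, C-8=C-8a double bond, allyl on C-1 cis to H-3a) | Cl[Ti](Cl)(Cl)OC=1CCCC(C)(C)[C@@H]2CC[C@@](C)(CC=C)C=12 | intermediate
15 | (1S,3aR,8aR)-1,4,4-trimethyl-1-(prop-2-en-1-yl)perhydroazulen-8-one (cis-fused, allyl cis to H-8a) | O=C1CCCC(C)(C)[C@@H]2CC[C@@](C)(CC=C)[C@H]12 | intermediate
16 | (1S,3aR,8aR)-1,4,4-trimethyl-1-(1,2,4-trioxolan-3-ylmethyl)perhydroazulen-8-one (both epimers at the trioxolane carbon) | O=C1CCCC(C)(C)[C@@H]2CC[C@@](C)(CC3OCOO3)[C@H]12 | intermediate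
17 | 2-[(1S,3aR,8aR)-1,4,4-trimethyl-8-oxodecahydroazulen-1-yl]acetaldehyde | O=C1CCCC(C)(C)[C@@H]2CC[C@@](C)(CC=O)[C@H]12 | intermediate
18 | (1S,3aR,8aR)-1-(2,2-dimethoxyethyl)-1,4,4-trimethylperhydroazulen-8-one | O=C1CCCC(C)(C)[C@@H]2CC[C@@](C)(CC(OC)OC)[C@H]12 | intermediate
19 | (1S,3aR,8aS)-1-(2,2-dimethoxyethyl)-1,4,4-trimethyl-8-methylideneperhydroazulene | C=C1CCCC(C)(C)[C@@H]2CC[C@@](C)(CC(OC)OC)[C@H]12 | intermediate
20 | (1R,3aR,8aS)-1-[(E)-2-methoxyethenyl]-1,4,4-trimethyl-8-methylideneperhydroazulene | C=C1CCCC(C)(C)[C@@H]2CC[C@@](C)(/C=C/OC)[C@H]12 | intermediate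
21 | methyl (R)-2-hydroxybut-3-enoate | C=C[C@@H](O)C(=O)OC | starting material
22 | tert-butyl acrylate | C=CC(=O)OC(C)(C)C | starting material
23 | 5-tert-butyl 1-methyl (2R,3E)-2-hydroxypent-3-enedioate | O[C@H](/C=C/C(=O)OC(C)(C)C)C(=O)OC | intermediate
24 | 5-tert-butyl 1-methyl (2R,3E)-2-{(1S,2S)-2-bromo-1-methoxy-2-[(1R,3aR,8aS)-1,4,4-trimethyl-8-methylidenedecahydroazulen-1-yl]ethoxy}pent-3-enedioate | C=C1CCCC(C)(C)[C@@H]2CC[C@@](C)([C@H](Br)[C@@H](OC)O[C@H](/C=C/C(=O)OC(C)(C)C)C(=O)OC)[C@H]12 | intermediate
25 | methyl (2R,3R,4R,5S)-3-(2-tert-butoxy-2-oxoethyl)-5-methoxy-4-[(1R,3aR,8aS)-1,4,4-trimethyl-8-methylidenedecahydroazulen-1-yl]oxolane-2-carboxylate (ester and arm trans, arm and hydroazulenyl cis, hydroazulenyl and methoxy trans) | C=C1CCCC(C)(C)[C@@H]2CC[C@@](C)([C@@H]3[C@@H](OC)O[C@@H](C(=O)OC)[C@@H]3CC(=O)OC(C)(C)C)[C@H]12 | intermediate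
26 | trimethylsilyl ester corresponding to 25 (tert-butyl replaced by trimethylsilyl) | C=C1CCCC(C)(C)[C@@H]2CC[C@@](C)([C@@H]3[C@@H](OC)O[C@@H](C(=O)OC)[C@@H]3CC(=O)O[Si](C)(C)C)[C@H]12 | intermediate
27 | methyl (1S,5R,6R,8R)-3-oxo-8-[(1R,3aR,8aS)-1,4,4-trimethyl-8-methylidenedecahydroazulen-1-yl]-2,7-dioxabicyclo[3.2.1]octane-6-carboxylate (ester exo on C-6, hydroazulenyl on C-8 over the lactone ring) | C=C1CCCC(C)(C)[C@@H]2CC[C@@](C)([C@@H]3[C@@H]4OC(=O)C[C@H]3[C@H](C(=O)OC)O4)[C@H]12 | intermediate
28 | potassium enolate of 27 (C-3 enolate oxygen, C-3=C-4 double bond) | [K+].C=C1CCCC(C)(C)[C@@H]2CC[C@@](C)([C@@H]3[C@@H]4OC([O-])=C[C@H]3[C@H](C(=O)OC)O4)[C@H]12 | intermediate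
29 | methyl (1S,4S,5S,6R,8R)-4-hydroxy-3-oxo-8-[(1R,3aR,8aS)-1,4,4-trimethyl-8-methylidenedecahydroazulen-1-yl]-2,7-dioxabicyclo[3.2.1]octane-6-carboxylate (hydroxyl trans to the hydroazulenyl group) | C=C1CCCC(C)(C)[C@@H]2CC[C@@](C)([C@@H]3[C@@H]4OC(=O)[C@@H](O)[C@H]3[C@H](C(=O)OC)O4)[C@H]12 | intermediate
30 | methyl (1S,4S,5R,6R,8R)-4-acetoxy-3-oxo-8-[(1R,3aR,8aS)-1,4,4-trimethyl-8-methylidenedecahydroazulen-1-yl]-2,7-dioxabicyclo[3.2.1]octane-6-carboxylate (CNP0215240.1) | C=C1CCCC(C)(C)[C@@H]2CC[C@@](C)([C@@H]3[C@@H]4OC(=O)[C@@H](OC(C)=O)[C@H]3[C@H](C(=O)OC)O4)[C@H]12 | target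

**Step count**

Total step count: 15.
Longest linear sequence: 14 steps (steps 1–9 and 11–15); step 10 is a one-step branch.

**Steps most likely to fail**

Step 12. The radical carbon may lose its facial bias, so that the hydroazulenyl group ends trans to the acetate arm, or the acetal epimers of step 11 may prove inseparable and feed the wrong chair into the cyclisation. The fallback replaces kinetic by thermodynamic control of the bridge CH. It sets out from 24, used together with its acetal epimer, the (1R,2R)-bromoacetal F1. Cathodic cyclisation under the conditions of step 12 should then give 25 mixed with the all-trans tetrahydrofuran F2, which differs from 25 only at the bridge CH and the acetal carbon. TMSOTf and iPr2NEt (CH2Cl2, −20 °C) eliminate methanol from both to a single compound, the 2,3-dihydrofuran F3, in which the bridge carbon is trigonal. TMSOTf and 2,6-lutidine followed by aqueous work-up free the dihydrofuran acid F4. PPTS in CH2Cl2 then adds the carboxylic acid across the enol ether reversibly (hydroacyloxylation of an enol ether). Of the two possible bicyclic lactones, only the one whose hydroazulenyl group on C-8 points away from the exo methyl ester on C-6 is free of a severe 1,3-interaction, so the equilibrium should settle on 27, where the fallback comes back to the route.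

Step 14. The enolate of the acyl acetal may fragment with opening of the lactone, the base may attack the hydrogen beside the methyl ester, or the oxidant may fail to discriminate the enolate faces. The fallback oxidises before the lactone is closed and then acylates stereoconvergently. It sets out from 25. LiN(iPr)2 (THF, −78 °C) deprotonates the unhindered CH2 of the tert-butyl ester, and 2-(phenylsulfonyl)-3-phenyloxaziridine gives the α-hydroxy tert-butyl ester F5 as both carbinol epimers. TMSOTf and 2,6-lutidine as in step 13, followed by HF·pyridine to remove the silyl ether, close the lactone and should give 29 together with its carbinol epimer, the (4R)-hydroxy lactone F6, separable as diastereomers. 29 is acetylated as in step 15. F6 is acetylated with inversion under Mitsunobu conditions (AcOH, PPh3, DIAD), the acetate entering anti to the hydroazulenyl group. Both epimers thus come back to the route at 30.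

Step 6. Protonation of the titanium enolate on the wrong face, or later epimerisation at C-8a, would give the trans ring fusion, and the tetrasubstituted enone may react sluggishly. The fallback fixes the ring fusion in the ring-forming event. It sets out from 10. Horner–Wadsworth–Emmons olefination of the methyl ketone (triethyl phosphonoacetate, NaH, THF) gives the enone enoate F7. The copper hydride catalyst of step 4 with PhMe2SiH reduces the ring enone to its silyl enol ether, and Bu4NF then triggers the intramolecular Michael addition to the β-methyl enoate. This can only close cis and should place the smaller methyl group on the concave face, giving the keto ester F8. Cp2TiMe2 gives the methylidene ester F9, iBu2AlH (−78 °C) the aldehyde F10, and CH(OMe)3 with PPTS in MeOH the dimethyl acetal 19, where the fallback comes back to the route.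

Further compounds
F1 | step 12 | 5-tert-butyl 1-methyl (2R,3E)-2-{(1R,2R)-2-bromo-1-methoxy-2-[(1R,3aR,8aS)-1,4,4-trimethyl-8-methylidenedecahydroazulen-1-yl]ethoxy}pent-3-enedioate (acetal epimer of 24) | C=C1CCCC(C)(C)[C@@H]2CC[C@@](C)([C@@H](Br)[C@H](OC)O[C@H](/C=C/C(=O)OC(C)(C)C)C(=O)OC)[C@H]12
F2 | step 12 | methyl (2R,3R,4S,5R)-3-(2-tert-butoxy-2-oxoethyl)-5-methoxy-4-[(1R,3aR,8aS)-1,4,4-trimethyl-8-methylidenedecahydroazulen-1-yl]oxolane-2-carboxylate (all-trans tetrahydrofuran) | C=C1CCCC(C)(C)[C@@H]2CC[C@@](C)([C@H]3[C@H](OC)O[C@@H](C(=O)OC)[C@@H]3CC(=O)OC(C)(C)C)[C@H]12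
F3 | step 12 | methyl (2R,3R)-3-(2-tert-butoxy-2-oxoethyl)-4-[(1R,3aR,8aS)-1,4,4-trimethyl-8-methylidenedecahydroazulen-1-yl]-2,3-dihydrofuran-2-carboxylate | C=C1CCCC(C)(C)[C@@H]2CC[C@@](C)(C3=CO[C@@H](C(=O)OC)[C@@H]3CC(=O)OC(C)(C)C)[C@H]12
F4 | step 12 | 2-{(2R,3R)-2-(methoxycarbonyl)-4-[(1R,3aR,8aS)-1,4,4-trimethyl-8-methylidenedecahydroazulen-1-yl]-2,3-dihydrofuran-3-yl}acetic acid | C=C1CCCC(C)(C)[C@@H]2CC[C@@](C)(C3=CO[C@@H](C(=O)OC)[C@@H]3CC(=O)O)[C@H]12
F5 | step 14 | methyl 3-(2-tert-butoxy-1-hydroxy-2-oxoethyl)-5-methoxy-4-[(1R,3aR,8aS)-1,4,4-trimethyl-8-methylidenedecahydroazulen-1-yl]oxolane-2-carboxylate (ring configured as in 25, both epimers at the carbinol carbon) | C=C1CCCC(C)(C)[C@@H]2CC[C@@](C)([C@@H]3[C@@H](OC)O[C@@H](C(=O)OC)[C@@H]3C(O)C(=O)OC(C)(C)C)[C@H]12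
F6 | step 14 | (4R)-epimer of 29, hydroxyl cis to the hydroazulenyl group | C=C1CCCC(C)(C)[C@@H]2CC[C@@](C)([C@@H]3[C@@H]4OC(=O)[C@H](O)[C@H]3[C@H](C(=O)OC)O4)[C@H]12
F7 | step 6 | ethyl (E)-5-(7,7-dimethyl-3-oxocyclohept-1-en-1-yl)-3-methylpent-2-enoate | CCOC(=O)/C=C(\C)CCC1=CC(=O)CCCC1(C)C
F8 | step 6 | ethyl 2-[(1S,3aR,8aR)-1,4,4-trimethyl-8-oxodecahydroazulen-1-yl]acetate | O=C1CCCC(C)(C)[C@@H]2CC[C@@](C)(CC(=O)OCC)[C@H]12
F9 | step 6 | ethyl 2-[(1S,3aR,8aS)-1,4,4-trimethyl-8-methylidenedecahydroazulen-1-yl]acetate | C=C1CCCC(C)(C)[C@@H]2CC[C@@](C)(CC(=O)OCC)[C@H]12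
F10 | step 6 | 2-[(1S,3aR,8aS)-1,4,4-trimethyl-8-methylidenedecahydroazulen-1-yl]acetaldehyde | C=C1CCCC(C)(C)[C@@H]2CC[C@@](C)(CC=O)[C@H]12
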